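The route cuts the C9–C11 bond between ring B and the side chain (labdane numbering). C9 lies next to C8, whose exocyclic methylene is a masked ketone. C11–C12=C13 is an allyl unit conjugated with the imide carbonyl C16. So an enolate carbon meets a π-allyl terminus. In one flask, a chlorinated bicyclic β-keto ester, whose ester carbon marks C9, is tied to the complete hydroxyethylidene succinimide. Palladium then exchanges the CO2 tether for the C9–C11 bond. This delivers every carbon except C17, with the E-alkene in place. The decalin comes from a polyene bicyclisation and a site-selective C–H chlorination. C17 and the 7β-acetate follow.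

Key step: step 6

Remark on numbering: ring A = C1–C5 and C10; ring B = C5–C10; C17 = exocyclic CH2 on C8; C11–C16 = side chain, with C15 and C16 the imide carbonyls. α is the face opposite to the C10 methyl group.

Assumption: N-tert-butyl-N-chloro-3,5-bis(trifluoromethyl)benzamide is treated as a purchasable reagent.

Step 1
Reactants: 1 methyl acetoacetate; 2 geranyl bromide
Product: 4 methyl (6E)-7,11-dimethyl-3-oxododeca-6,10-dienoate, via acetoacetate dianion 3 (not isolated)
Conditions: NaH, THF, 0 °C; n-BuLi, 0 °C; 2, 0→23 °C; aq. HCl quench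
Reagents that add atoms: none
Why: Dianion γ-alkylation of a β-keto ester: the terminal, more basic carbanion of 3 displaces the primary allylic bromide by SN2 without touching the E-alkene, and no stereocentre is formed.

Step 2
Reactants: 4 methyl (6E)-7,11-dimethyl-3-oxododeca-6,10-dienoate
Product: 5 racemic methyl (1R*,4aS*,8aS*)-5,5,8a-trimethyl-2-oxodecahydronaphthalene-1-carboxylate
Conditions: SnCl4 (1.5 equiv), water-saturated CH2Cl2, 0→23 °C
Reagents that add atoms: none
Why: Cationic polyene bicyclisation ended by the SnCl4-bound enol of the β-keto ester: chair–chair folding with anti addition across the E C5=C10 alkene sets 5-H and 10-Me trans, and the epimerisable C9 ester settles equatorial, so one racemic diastereomer should result.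

Step 3
Reactants: 5 racemic bicyclic keto ester
Product: 6 methyl (1R,4aS,8aS)-5,5,8a-trimethyl-2-oxodecahydronaphthalene-1-carboxylate
Conditions: preparative SFC, amylose tris(3,5-dimethylphenylcarbamate) phase, CO2/MeOH
Reagents that add atoms: none
Why: Resolution of a racemate by chromatography on a chiral stationary phase: no bond changes, and the enantiomer with 5α-H and 10β-Me is carried on, which fixes the absolute configuration of every later centre.

Step 4
Reactants: 6 methyl (1R,4aS,8aS)-5,5,8a-trimethyl-2-oxodecahydronaphthalene-1-carboxylate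
Product: 7 methyl (1R,4aS,7S,8aS)-7-chloro-5,5,8a-trimethyl-2-oxodecahydronaphthalene-1-carboxylate (2α-chloride)
Conditions: N-tert-butyl-N-chloro-3,5-bis(trifluoromethyl)benzamide (1.2 equiv), Cs2CO3, PhH, visible light, 55 °C
Reagents that add atoms: N-tert-butyl-N-chloro-3,5-bis(trifluoromethyl)benzamide CC(C)(C)N(Cl)C(=O)c1cc(C(F)(F)F)cc(C(F)(F)F)c1
Why: Amidyl-radical C–H chlorination (hydrogen atom transfer, then chlorine atom transfer in a radical chain): ring B is switched off by C8=O and the ester, C1 and C3 are shielded by the quaternary C10 and C4, so the bulky electrophilic radical takes a C2 hydrogen, and chlorine is delivered to the α face because the β face carries two syn-axial methyl groups, giving the equatorial 2α-chloride.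

Step 5
Reactants: 8 maleimide; 9 glycolaldehyde dimer (1,4-dioxane-2,5-diol)
Product: 11 (3E)-3-(2-hydroxyethylidene)pyrrolidine-2,5-dione, via succinimide phosphorane 10 (not isolated)
Conditions: PPh3, acetone, 56 °C; then 9, MeOH, 65 °C
Reagents that add atoms: none
Why: Phosphine addition to maleimide and a proton shift give the stabilised ylide 10, whose Wittig reaction with glycolaldehyde (released from its dimer) should give the E-alkene, with the CH2OH group trans to C16=O.

Step 6
Reactants: 7 chloro keto ester; 11 (3E)-3-(2-hydroxyethylidene)pyrrolidine-2,5-dione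
Product: 16 2α-chloro-8-oxo-17-norlabd-12(E)-ene-15,16-dicarboximide (5α-H, 9α-H, 10β-Me), via allyl keto ester 12 (not isolated), via N-silyl allyl ester 13 (not isolated), via allylated keto acid 14 (not isolated), via N-silyl keto imide 15 (not isolated)
Conditions: DMAP (0.3 equiv), 4 Å MS, PhMe, 105 °C; cool to 23 °C, N-methyl-N-(trimethylsilyl)trifluoroacetamide (2 equiv); Pd2(dba)3 (2.5 mol %), PPh3 (10 mol %), 23→40 °C; 1 M aq. HCl/THF work-up
Reagents that add atoms: none
Why: DMAP-mediated ester exchange first ties alcohol 11 to the C9 carboxyl group of 7 (12), the silylating agent masks the acidic imide N–H (13), and zerovalent palladium then ionises the allylic C11–O bond to a π-allyl cation spanning C11–C12–C13, paired with the β-keto carboxylate. Because C9 still bears a hydrogen, proton relay to the carboxylate gives the stabilised C8–C9 enolate, which attacks the CH2 terminus C11 from outside, and acid 14 then loses CO2 through the usual six-centre path; the closest known reaction type is the Tsuji–Saegusa decarboxylative allylation of allyl β-keto esters, the palladium version of the Carroll [3,3] rearrangement. No ring is closed. The only new stereocentre is C9: it is fixed when C9 takes up its proton after loss of CO2 along the axial α trajectory, away from the axial 10-methyl group, and because C9 stays next to C8=O the acidic work-up lets any 9α-chain epimer drain into the equatorial 9β isomer of the rigid trans-decalin. Regioselectivity on the decalin (C9, not C7, towards which a free 8-ketone would enolise) is secured by the carboxyl group that leaves from C9; on the allyl unit, attack at C11 instead of the fully substituted C13 keeps C12=C13 conjugated with C16=O, and the E geometry is the thermodynamic one of that alkylidene imide. The secondary C2 chloride is inert to zerovalent palladium under these conditions.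

Step 7
Reactants: 16 keto imide
Product: 17 2α-chlorolabda-8(17),12(E)-diene-15,16-dicarboximide
Conditions: Zn, CH2Br2, TiCl4, THF/CH2Cl2, 0→23 °C (excess reagent for the N–H)
Reagents that add atoms: dibromomethane BrCBr
Why: Takai–Lombardo methylenation: the non-basic gem-dimetallic CH2 reagent adds to the hindered, enolisable C8 ketone without epimerising C9 and leaves the imide, the conjugated alkene and the chloride alone.

Step 8
Reactants: 17 diene imide
Product: 18 2α-chloro-7α-hydroxylabda-8(17),12(E)-diene-15,16-dicarboximide
Conditions: SeO2 (0.5 equiv), t-BuOOH, CH2Cl2, 23 °C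
Reagents that add atoms: selenium dioxide O=[Se]=O (oxygen carrier); tert-butyl hydroperoxide CC(C)(C)OO (terminal oxygen source)
Why: SeO2 allylic hydroxylation (ene reaction, then [2,3]-sigmatropic shift): the electron-rich C8=C17 alkene reacts in preference to the imide-conjugated one, the CH2 at C7 in preference to the hindered methine C9, and oxygen arrives axially on the open α face to give the 7α-alcohol.

Step 9
Reactants: 18 7α-alcohol
Product: 19 2α-chloro-7-oxolabda-8(17),12(E)-diene-15,16-dicarboximide
Conditions: Dess–Martin periodinane, CH2Cl2, 0→23 °C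
Reagents that add atoms: none
Why: Dess–Martin oxidation turns the wrongly configured allylic alcohol into the α-methylene ketone under mild conditions that should not move the exocyclic alkene into the ring.

Step 10
Reactants: 19 α-methylene ketone
Product: 20 2α-chloro-7β-hydroxylabda-8(17),12(E)-diene-15,16-dicarboximide
Conditions: NaBH4, CeCl3·7H2O, MeOH, −40 °C
Reagents that add atoms: none
Why: Luche reduction: the cerium-modified borohydride adds 1,2 and axially from the α face of the ring B chair, which sets the equatorial 7β-alcohol (7S) and spares the imide.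

Step 11
Reactants: 20 7β-alcohol
Product: 21 7β-acetoxy-2α-chlorolabda-8(17),12(E)-diene-15,16-dicarboximide (target)
Conditions: Ac2O, pyridine, 0→23 °C
Reagents that add atoms: acetic anhydride CC(=O)OC(C)=O
Why: Acetylation of the secondary allylic alcohol with Ac2O/pyridine; the weakly nucleophilic imide N–H stays free (any N-acetyl imide is cleaved on aqueous work-up) and no stereocentre is touched.

Compound list
1 | methyl acetoacetate | COC(=O)CC(C)=O | starting material
2 | geranyl bromide | CC(C)=CCC/C(C)=C/CBr | starting material
3 | sodium lithium dianion of methyl acetoacetate | [Na+].[Li+].[CH2-]C(=O)[CH-]C(=O)OC | intermediate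
4 | methyl (6E)-7,11-dimethyl-3-oxododeca-6,10-dienoate | CC(C)=CCC/C(C)=C/CCC(=O)CC(=O)OC | intermediate
5 | racemic methyl (1R*,4aS*,8aS*)-5,5,8a-trimethyl-2-oxodecahydronaphthalene-1-carboxylate (both enantiomers) | O=C1CC[C@H]2C(C)(C)CCC[C@]2(C)[C@H]1C(=O)OC.O=C1CC[C@@H]2C(C)(C)CCC[C@@]2(C)[C@@H]1C(=O)OC | intermediate
6 | methyl (1R,4aS,8aS)-5,5,8a-trimethyl-2-oxodecahydronaphthalene-1-carboxylate | O=C1CC[C@H]2C(C)(C)CCC[C@]2(C)[C@H]1C(=O)OC | intermediate
7 | methyl (1R,4aS,7S,8aS)-7-chloro-5,5,8a-trimethyl-2-oxodecahydronaphthalene-1-carboxylate | O=C1CC[C@H]2C(C)(C)C[C@H](Cl)C[C@]2(C)[C@H]1C(=O)OC | intermediate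
8 | maleimide | O=C1C=CC(=O)N1 | starting material
9 | glycolaldehyde dimer (1,4-dioxane-2,5-diol) | OC1COC(O)CO1 | starting material
10 | 3-(triphenylphosphoranylidene)pyrrolidine-2,5-dione | O=C1CC(=P(c2ccccc2)(c2ccccc2)c2ccccc2)C(=O)N1 | intermediate
11 | (3E)-3-(2-hydroxyethylidene)pyrrolidine-2,5-dione | OC/C=C1\CC(=O)NC1=O | intermediate
12 | (2E)-2-(2,5-dioxopyrrolidin-3-ylidene)ethyl ester of the acid of 7 | O=C1CC[C@H]2C(C)(C)C[C@H](Cl)C[C@]2(C)[C@H]1C(=O)OC/C=C1\CC(=O)NC1=O | intermediate
13 | N-trimethylsilyl derivative of 12 | O=C1CC[C@H]2C(C)(C)C[C@H](Cl)C[C@]2(C)[C@H]1C(=O)OC/C=C1\CC(=O)N([Si](C)(C)C)C1=O | intermediate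
14 | 9α-allylated 8-oxo-9β-carboxylic acid (N-silyl) | O=C1CC[C@H]2C(C)(C)C[C@H](Cl)C[C@]2(C)[C@@]1(C/C=C1\CC(=O)N([Si](C)(C)C)C1=O)C(=O)O | intermediate
15 | N-trimethylsilyl derivative of 16 | O=C1CC[C@H]2C(C)(C)C[C@H](Cl)C[C@]2(C)[C@H]1C/C=C1\CC(=O)N([Si](C)(C)C)C1=O | intermediate
16 | 2α-chloro-8-oxo-17-norlabd-12(E)-ene-15,16-dicarboximide | O=C1CC[C@H]2C(C)(C)C[C@H](Cl)C[C@]2(C)[C@H]1C/C=C1\CC(=O)NC1=O | intermediate
17 | 2α-chlorolabda-8(17),12(E)-diene-15,16-dicarboximide | C=C1CC[C@H]2C(C)(C)C[C@H](Cl)C[C@]2(C)[C@H]1C/C=C1\CC(=O)NC1=O | intermediate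
18 | 2α-chloro-7α-hydroxylabda-8(17),12(E)-diene-15,16-dicarboximide | C=C1[C@H](O)C[C@H]2C(C)(C)C[C@H](Cl)C[C@]2(C)[C@H]1C/C=C1\CC(=O)NC1=O | intermediate
19 | 2α-chloro-7-oxolabda-8(17),12(E)-diene-15,16-dicarboximide | C=C1C(=O)C[C@H]2C(C)(C)C[C@H](Cl)C[C@]2(C)[C@H]1C/C=C1\CC(=O)NC1=O | intermediate
20 | 2α-chloro-7β-hydroxylabda-8(17),12(E)-diene-15,16-dicarboximide | C=C1[C@@H](O)C[C@H]2C(C)(C)C[C@H](Cl)C[C@]2(C)[C@H]1C/C=C1\CC(=O)NC1=O | intermediate
21 | 7β-acetoxy-2α-chlorolabda-8(17),12(E)-diene-15,16-dicarboximide | C=C1[C@@H](OC(C)=O)C[C@H]2C(C)(C)C[C@H](Cl)C[C@]2(C)[C@H]1C/C=C1\CC(=O)NC1=O | target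

Total steps: 11. Longest linear sequence: 10 (steps 1–4 and 6–11).

Steps most likely to fail

Step 6. Three processes may intervene:
- The π-allyl intermediate may lose a proton from C14, which is elimination towards a vinylmaleimide.
- The C9 nucleophile may be protonated before it couples.
- Nitrogen may be allylated if silylation is incomplete.

The fallback sets out from 7 and comes back at 16. It brings in only three carbons first and builds the sensitive imide afterwards under neutral conditions.
- Ester exchange of 7 with allyl alcohol (DMAP, PhMe, 105 °C) gives the allyl keto ester F1.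
- Decarboxylative allylation of F1 with Pd(PPh3)4 in THF meets no acidic partner and gives the 9β-allyl ketone F2.
- Ozonolysis of the terminal alkene (O3, CH2Cl2, −78 °C, then PPh3) gives the C12 aldehyde F3.
- A Wittig reaction of F3 with ylide 10 in warm MeOH, selective for the aldehyde over the hindered C8 ketone, gives 16.

Step 4. Ionic chlorination at the enolisable C9 position by the N-chloroamide and carbonate may compete with the radical chain and use up the reagent. Site selectivity may also erode.

The fallback sets out from 6 and comes back at 7. It blocks C9 on purpose.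
- SO2Cl2 in CH2Cl2 gives the 9α-chloro keto ester F4, which has no acidic hydrogen left between the carbonyl groups.
- The same amidyl-radical chlorination then gives the 2α,9α-dichloro keto ester F5.
- Zn in AcOH removes only the activated C9 chloride by reduction and returns 7.

Step 7. Addition to the hindered C8 carbonyl may be slow. Zinc or low-valent titanium may meanwhile reduce or attack the alkylidene imide.

The fallback sets out from 16 and comes back at 17. It is a two-stage Peterson olefination.
- Me3SiCH2MgCl/CeCl3 (3 equiv, THF, −78 °C; the first equivalent deprotonates the imide and so protects the conjugated alkene) adds to C8 from the α face. This gives the 8β-hydroxy-8α-(trimethylsilylmethyl) imide F6.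
- HF·pyridine then triggers the elimination to 17.

Further compounds
F1 | step 6 | allyl (1R,4aS,7S,8aS)-7-chloro-5,5,8a-trimethyl-2-oxodecahydronaphthalene-1-carboxylate | O=C1CC[C@H]2C(C)(C)C[C@H](Cl)C[C@]2(C)[C@H]1C(=O)OCC=C
F2 | step 6 | 9β-allyl-2α-chloro 8-ketone (1-allyl-7-chloro-5,5,8a-trimethyloctahydronaphthalen-2(1H)-one) | O=C1CC[C@H]2C(C)(C)C[C@H](Cl)C[C@]2(C)[C@H]1CC=C
F3 | step 6 | 2-(7-chloro-5,5,8a-trimethyl-2-oxodecahydronaphthalen-1-yl)acetaldehyde (9β chain) | O=C1CC[C@H]2C(C)(C)C[C@H](Cl)C[C@]2(C)[C@H]1CC=O
F4 | step 4 | methyl 9α-chloro-8-oxo keto ester (1-chloro derivative of 6) | O=C1CC[C@H]2C(C)(C)CCC[C@]2(C)[C@@]1(Cl)C(=O)OC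
F5 | step 4 | methyl 2α,9α-dichloro-8-oxo keto ester (1,7-dichloro derivative of 6) | O=C1CC[C@H]2C(C)(C)C[C@H](Cl)C[C@]2(C)[C@@]1(Cl)C(=O)OC
F6 | step 7 | 2α-chloro-8β-hydroxy-8α-(trimethylsilylmethyl)-17-norlabd-12(E)-ene-15,16-dicarboximide | C[Si](C)(C)C[C@]1(O)CC[C@H]2C(C)(C)C[C@H](Cl)C[C@]2(C)[C@H]1C/C=C1\CC(=O)NC1=O
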